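**Retrosynthetic overview**
- Target 23 comes from 22 by removal of three MOM ethers. 22 comes from bis(tertiary boronate) 19 by a double Zweifel vinylation that puts a vinyl group where each boron was.
- 19 comes from bis-carbamate 13 and two molecules of homogeranyl boronate 16 by a two-directional lithiation–borylation, which forms both C3–C4 bonds and both quaternary carbons. The strategy rests on the fact that each quaternary C3 is benzylic (on C1 of ring A, on C5 of ring B) and carries a methyl group. Each is therefore the image of a 1-arylethyl carbinol, (R) on ring A and (S) on ring B.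
- 13 comes from an Ullmann C–O coupling of ring A ketophenol 4 with ring B aryl iodide 10, whose (S)-carbinol is already set and carbamoylated. The ring A ketone is reduced with the enantiomeric CBS catalyst and carbamoylated only after the coupling.
- No ring is formed: ring A is bought as 3,4-dihydroxyacetophenone and ring B as acetovanillone. Boronate 16 comes from geranyl bromide and CH2(Bpin)2.

Key step: step 13

Remark: ring A is the 3-hydroxy-4-aryloxyphenyl ring, ring B the 1-aryloxy-2,3-dihydroxyphenyl ring, and C3 is the quaternary carbon of each 3,7,11-trimethyldodeca-1,6,10-trien-3-yl chain; vinyllithium is assumed to be made from Sn(CH=CH2)4 and n-BuLi just before use.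

**Route**

Step 1
Reactants: 1 3,4-dihydroxyacetophenone
Product: 2 1-[4-(benzyloxy)-3-hydroxyphenyl]ethanone
Conditions: BnBr (1.05 equiv), NaHCO3, NaI (cat.), DMF, 40 °C
Reagents that add atoms: benzyl bromide, BrCc1ccccc1
Why: Williamson etherification under a weak base ionises only the 4-OH, which conjugation to the para acetyl group makes the more acidic phenol, so benzylation should occur there and leave the 3-OH free.

Step 2
Reactants: 2 1-[4-(benzyloxy)-3-hydroxyphenyl]ethanone
Product: 3 1-[4-(benzyloxy)-3-(methoxymethoxy)phenyl]ethanone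
Conditions: MOMCl, iPr2NEt, CH2Cl2, 0 °C → rt
Reagents that add atoms: chloromethyl methyl ether, COCCl
Why: Standard MOM ether formation, alkylation of the remaining phenol by the reactive α-chloro ether under amine base.

Step 3
Reactants: 3 1-[4-(benzyloxy)-3-(methoxymethoxy)phenyl]ethanone
Product: 4 1-[4-hydroxy-3-(methoxymethoxy)phenyl]ethanone
Conditions: H2 (1 atm), 10% Pd/C, EtOAc, rt
Reagents that add atoms: none
Why: Catalytic hydrogenolysis cleaves the aryl benzyl ether much faster than it reduces the aryl ketone at 1 atm in EtOAc, and the MOM acetal is inert to neutral hydrogenation.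

Step 4
Reactants: 5 acetovanillone
Product: 6 1-(4-hydroxy-3-iodo-5-methoxyphenyl)ethanone
Conditions: N-iodosuccinimide (1.05 equiv), TsOH·H2O (cat.), MeCN, rt
Reagents that add atoms: N-iodosuccinimide, O=C1CCC(=O)N1I
Why: Electrophilic aromatic iodination is directed by the free phenol to its only open ortho position (C5), as in the halogenation of vanillin-type phenols.

Step 5
Reactants: 6 1-(4-hydroxy-3-iodo-5-methoxyphenyl)ethanone
Product: 7 1-(3,4-dihydroxy-5-iodophenyl)ethanone
Conditions: BBr3, CH2Cl2, −78 °C → 0 °C; then H2O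
Reagents that add atoms: none
Why: Lewis-acid ether cleavage (bromide attacks the methyl group of the boron-complexed aryl methyl ether) should free the catechol while the aryl iodide and the ketone stay untouched.

Step 6
Reactants: 7 1-(3,4-dihydroxy-5-iodophenyl)ethanone
Product: 8 1-[3-iodo-4,5-bis(methoxymethoxy)phenyl]ethanone
Conditions: MOMCl (3 equiv), iPr2NEt (4 equiv), CH2Cl2, 0 °C → rt
Reagents that add atoms: chloromethyl methyl ether, COCCl
Why: Double MOM ether formation of the catechol under amine base, with excess of the small, reactive electrophile to drive the hindered 4-OH next to iodine to completion.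

Step 7
Reactants: 8 1-[3-iodo-4,5-bis(methoxymethoxy)phenyl]ethanone
Product: 9 (S)-1-[3-iodo-4,5-bis(methoxymethoxy)phenyl]ethanol
Conditions: (R)-Me-CBS oxazaborolidine (15 mol%), BH3·SMe2, THF, −20 °C; MeOH quench
Reagents that add atoms: none
Why: Corey–Bakshi–Shibata reduction, in which the (R)-oxazaborolidine tells aryl (large) from methyl (small) and should give the (S)-carbinol, the mirror image of the known (S)-catalyst/acetophenone outcome of (R)-1-phenylethanol; aryl iodide and MOM ethers are inert to borane at this temperature.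

Step 8
Reactants: 9 (S)-1-[3-iodo-4,5-bis(methoxymethoxy)phenyl]ethanol
Product: 10 (S)-1-[3-iodo-4,5-bis(methoxymethoxy)phenyl]ethyl N,N-diisopropylcarbamate
Conditions: iPr2NCOCl, Et3N, CH2Cl2, reflux
Reagents that add atoms: N,N-diisopropylcarbamoyl chloride, CC(C)N(C(C)C)C(=O)Cl
Why: O-Carbamoylation of the secondary alcohol takes place at oxygen only, so the C–O stereocentre is not touched and the (S) configuration is kept.

Step 9
Reactants: 4 1-[4-hydroxy-3-(methoxymethoxy)phenyl]ethanone; 10 (S)-1-[3-iodo-4,5-bis(methoxymethoxy)phenyl]ethyl N,N-diisopropylcarbamate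
Product: 11 (S)-1-{3-[4-acetyl-2-(methoxymethoxy)phenoxy]-4,5-bis(methoxymethoxy)phenyl}ethyl N,N-diisopropylcarbamate
Conditions: CuI (10 mol%), picolinic acid (20 mol%), K3PO4, DMSO, 90 °C
Reagents that add atoms: none
Why: Ullmann-type copper-catalysed C–O coupling with the picolinic acid ligand, which tolerates ortho substituents on both partners and works best with aryl iodides; ring A is kept as the ketone here because a benzylic carbamate para to a phenoxide would be expelled as a quinone methide, and the ring B stereocentre has no hydrogen acidic enough for K3PO4.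

Step 10
Reactants: 11 (S)-1-{3-[4-acetyl-2-(methoxymethoxy)phenoxy]-4,5-bis(methoxymethoxy)phenyl}ethyl N,N-diisopropylcarbamate
Product: 12 (S)-1-{3-[4-((R)-1-hydroxyethyl)-2-(methoxymethoxy)phenoxy]-4,5-bis(methoxymethoxy)phenyl}ethyl N,N-diisopropylcarbamate
Conditions: (S)-Me-CBS oxazaborolidine (15 mol%), BH3·SMe2, THF, −20 °C; MeOH quench
Reagents that add atoms: none
Why: CBS reduction under catalyst control with the (S)-oxazaborolidine should give the (R)-carbinol on ring A independently of the remote ring B stereocentre, and the hindered diisopropylcarbamate is not reduced by borane at −20 °C.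

Step 11
Reactants: 12 (S)-1-{3-[4-((R)-1-hydroxyethyl)-2-(methoxymethoxy)phenoxy]-4,5-bis(methoxymethoxy)phenyl}ethyl N,N-diisopropylcarbamate
Product: 13 bis(N,N-diisopropylcarbamate) of the tris-MOM diaryl ether diol, (R) at the ring A carbinol carbon and (S) at the ring B carbinol carbon
Conditions: iPr2NCOCl, Et3N, CH2Cl2, reflux
Reagents that add atoms: N,N-diisopropylcarbamoyl chloride, CC(C)N(C(C)C)C(=O)Cl
Why: O-Carbamoylation at oxygen with retention of the (R)-carbinol; the para oxygen is now an aryl ether, so the benzylic carbamate cannot be lost through a quinone methide.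

Step 12
Reactants: 14 geranyl bromide; 15 bis[(pinacolato)boryl]methane
Product: 16 (E)-homogeranyl pinacol boronate, 2-[(3E)-4,8-dimethylnona-3,7-dien-1-yl]-4,4,5,5-tetramethyl-1,3,2-dioxaborolane
Conditions: NaOtBu, THF, rt
Reagents that add atoms: none
Why: Deborylative alkylation of a geminal bis(boronate), in which tert-butoxide adds to one boron and releases the α-boryl carbanion that displaces bromide at the primary allylic carbon (SN2), so the E alkene is kept.

Step 13
Reactants: 13 bis(N,N-diisopropylcarbamate), (R) on ring A and (S) on ring B; 16 (E)-homogeranyl pinacol boronate (3 equiv)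
Product: 19 bis(tertiary pinacol boronic ester) of the tris-MOM diaryl ether (R at the ring A carbon; S at the ring B carbon), via dilithiated bis-carbamate 17 (not isolated), via dilithium bis-boronate complex 18 (not isolated)
Conditions: s-BuLi (2.6 equiv), Et2O, −78 °C, 1 h; 16 (3.0 equiv), −78 °C, 2 h; MgBr2 in MeOH, −78 °C → rt, 16 h
Reagents that add atoms: none
Why: sec-Butyllithium, guided by each carbamate carbonyl, removes each benzylic hydrogen with retention to give configurationally stable α-oxybenzyllithiums, boronate 16 captures each C–Li bond with retention, and in the two ate complexes the homogeranyl group shifts from boron to carbon anti to the departing carbamate, which forms both C3–C4 bonds. The closest known reaction type is the lithiation–borylation of enantioenriched secondary benzylic carbamates with primary alkyl pinacol boronates to give tertiary boronic esters, run here at two independent sites of one molecule. No ring is closed. Each quaternary stereocentre is set only by the configuration of its own carbinol carbon, boron taking the place of hydrogen and homogeranyl entering opposite to oxygen, so the (R)-carbamate on ring A gives the (R)-boronate carbon and the (S)-carbamate on ring B the (S) one. The step needs benzylic deprotonation to win over ortho-lithiation next to the MOM and aryl ether oxygens, which the carbamate-directed benzylic acidity in Et2O without a diamine should secure, and the alkenes of 16 never meet the base because 16 is added only after lithiation. It also needs the 1,2-shift to outrun dissociation of the ate complexes back to the lithiated carbamates, which MgBr2 in MeOH and the good migrating ability of a primary alkyl group secure.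

Step 14
Reactants: 19 bis(tertiary pinacol boronic ester)
Product: 22 tris-MOM ether of the target (both vinyl groups in place), via dilithium bis(vinylboronate) complex 20 (not isolated), via bis(β-iodoalkyl boronic ester) 21 (not isolated)
Conditions: CH2=CHLi (6 equiv, from Sn(CH=CH2)4 + n-BuLi), THF, −78 °C; I2 (6 equiv) in MeOH, −78 °C; NaOMe in MeOH, −78 °C → rt
Reagents that add atoms: vinyllithium, [Li]C=C
Why: Zweifel olefination, in which vinyllithium forms the vinyl boronate complex, iodine triggers 1,2-migration of the tertiary benzylic carbon from boron to the vinyl α-carbon with retention and methoxide induces anti elimination of boron and iodide, so both quaternary centres keep their configuration; iodine is matched to vinyllithium so that none remains for the chain alkenes.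

Step 15
Reactants: 22 tris-MOM ether of the target
Product: 23 target, 3-{2-hydroxy-4-[(3R,6E)-3,7,11-trimethyldodeca-1,6,10-trien-3-yl]phenoxy}-5-[(3S,6E)-3,7,11-trimethyldodeca-1,6,10-trien-3-yl]benzene-1,2-diol
Conditions: TsOH·H2O, degassed MeOH, Ar, rt → 40 °C
Reagents that add atoms: none
Why: Acid-catalysed transacetalisation of the three aryl MOM ethers to methanol under mild sulfonic acid conditions should spare the trisubstituted alkenes and the all-carbon quaternary centres, and exclusion of air protects the catechol units from oxidation.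

**Compound list**

1 | 3,4-dihydroxyacetophenone | CC(=O)c1ccc(O)c(O)c1 | starting material
2 | 1-[4-(benzyloxy)-3-hydroxyphenyl]ethanone | CC(=O)c1ccc(OCc2ccccc2)c(O)c1 | intermediate
3 | 1-[4-(benzyloxy)-3-(methoxymethoxy)phenyl]ethanone | CC(=O)c1ccc(OCc2ccccc2)c(OCOC)c1 | intermediate
4 | 1-[4-hydroxy-3-(methoxymethoxy)phenyl]ethanone (ring A ketophenol) | CC(=O)c1ccc(O)c(OCOC)c1 | intermediate
5 | acetovanillone, 1-(4-hydroxy-3-methoxyphenyl)ethanone | CC(=O)c1ccc(O)c(OC)c1 | starting material
6 | 1-(4-hydroxy-3-iodo-5-methoxyphenyl)ethanone | CC(=O)c1cc(I)c(O)c(OC)c1 | intermediate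
7 | 1-(3,4-dihydroxy-5-iodophenyl)ethanone | CC(=O)c1cc(I)c(O)c(O)c1 | intermediate
8 | 1-[3-iodo-4,5-bis(methoxymethoxy)phenyl]ethanone | CC(=O)c1cc(I)c(OCOC)c(OCOC)c1 | intermediate
9 | (S)-1-[3-iodo-4,5-bis(methoxymethoxy)phenyl]ethanol | C[C@H](O)c1cc(I)c(OCOC)c(OCOC)c1 | intermediate
10 | (S)-1-[3-iodo-4,5-bis(methoxymethoxy)phenyl]ethyl N,N-diisopropylcarbamate | C[C@H](OC(=O)N(C(C)C)C(C)C)c1cc(I)c(OCOC)c(OCOC)c1 | intermediate
11 | (S)-1-{3-[4-acetyl-2-(methoxymethoxy)phenoxy]-4,5-bis(methoxymethoxy)phenyl}ethyl N,N-diisopropylcarbamate | CC(=O)c1ccc(Oc2cc([C@H](C)OC(=O)N(C(C)C)C(C)C)cc(OCOC)c2OCOC)c(OCOC)c1 | intermediate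
12 | ring A (R)-carbinol, ring B (S)-carbamate of the tris-MOM diaryl ether | C[C@@H](O)c1ccc(Oc2cc([C@H](C)OC(=O)N(C(C)C)C(C)C)cc(OCOC)c2OCOC)c(OCOC)c1 | intermediate
13 | bis(N,N-diisopropylcarbamate), (R) on ring A and (S) on ring B (key-step precursor) | C[C@@H](OC(=O)N(C(C)C)C(C)C)c1ccc(Oc2cc([C@H](C)OC(=O)N(C(C)C)C(C)C)cc(OCOC)c2OCOC)c(OCOC)c1 | intermediate
14 | geranyl bromide | CC(C)=CCC/C(C)=C/CBr | starting material
15 | bis[(pinacolato)boryl]methane | CC1(C)OB(CB2OC(C)(C)C(C)(C)O2)OC1(C)C | starting material
16 | (E)-homogeranyl pinacol boronate | CC(C)=CCC/C(C)=C/CCB1OC(C)(C)C(C)(C)O1 | intermediate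
17 | dilithiated bis-carbamate, lithium in place of each benzylic hydrogen with retention | C[C@@]([Li])(OC(=O)N(C(C)C)C(C)C)c1ccc(Oc2cc([C@]([Li])(C)OC(=O)N(C(C)C)C(C)C)cc(OCOC)c2OCOC)c(OCOC)c1 | intermediate (not isolated)
18 | dilithium bis-boronate complex, each benzylic carbon bound to the carbamate oxygen and to a homogeranyl(pinacolato)borate | C[C@@]([B-]3(CC/C=C(\C)CCC=C(C)C)OC(C)(C)C(C)(C)O3)(OC(=O)N(C(C)C)C(C)C)c1ccc(Oc2cc([C@]([B-]4(CC/C=C(\C)CCC=C(C)C)OC(C)(C)C(C)(C)O4)(C)OC(=O)N(C(C)C)C(C)C)cc(OCOC)c2OCOC)c(OCOC)c1.[Li+].[Li+] | intermediate (not isolated)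
19 | bis(tertiary pinacol boronic ester), boron in place of each future vinyl group, (R) at the ring A carbon and (S) at the ring B carbon (key-step product) | CC1(C)OB(OC1(C)C)[C@@](C)(CC/C=C(\C)CCC=C(C)C)c1ccc(Oc2cc([C@](C)(B3OC(C)(C)C(C)(C)O3)CC/C=C(\C)CCC=C(C)C)cc(OCOC)c2OCOC)c(OCOC)c1 | intermediate
20 | dilithium bis(vinylboronate) complex | C=C[B-]3(OC(C)(C)C(C)(C)O3)[C@@](C)(CC/C=C(\C)CCC=C(C)C)c1ccc(Oc2cc([C@](C)([B-]4(C=C)OC(C)(C)C(C)(C)O4)CC/C=C(\C)CCC=C(C)C)cc(OCOC)c2OCOC)c(OCOC)c1.[Li+].[Li+] | intermediate (not isolated)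
21 | bis(β-iodoalkyl boronic ester), each quaternary carbon bound to CH(Bpin)CH2I, configuration at CH(Bpin) not controlled | ICC(B3OC(C)(C)C(C)(C)O3)[C@@](C)(CC/C=C(\C)CCC=C(C)C)c1ccc(Oc2cc([C@](C)(C(CI)B4OC(C)(C)C(C)(C)O4)CC/C=C(\C)CCC=C(C)C)cc(OCOC)c2OCOC)c(OCOC)c1 | intermediate (not isolated)
22 | tris-MOM ether of the target | C=C[C@@](C)(CC/C=C(\C)CCC=C(C)C)c1ccc(Oc2cc([C@](C)(C=C)CC/C=C(\C)CCC=C(C)C)cc(OCOC)c2OCOC)c(OCOC)c1 | intermediate
23 | CNP0230356.1, 3-{2-hydroxy-4-[(3R,6E)-3,7,11-trimethyldodeca-1,6,10-trien-3-yl]phenoxy}-5-[(3S,6E)-3,7,11-trimethyldodeca-1,6,10-trien-3-yl]benzene-1,2-diol | C=C[C@@](C)(CC/C=C(\C)CCC=C(C)C)c1ccc(Oc2cc([C@](C)(C=C)CC/C=C(\C)CCC=C(C)C)cc(O)c2O)c(O)c1 | target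

**Step count**

Total steps: 15. Longest linear sequence: 11 steps (acetovanillone 5 through steps 4–11 and 13–15).

**Steps most likely to fail**

Step 13 (key step). The second lithiation may stay incomplete, ortho-lithiation beside the MOM ethers may compete, and reversal of one ate complex may erode stereospecificity at one site, giving mixtures of mono- and bis-adducts and of diastereomers. The fallback builds one quaternary centre at a time, setting out from 12 and coming back at 22. The ring A carbinol of 12 is silylated (TBSCl, imidazole, DMF) to the ring A tert-butyldimethylsilyl ether ring B carbamate F1. A single lithiation–borylation at ring B (s-BuLi 1.3 equiv, Et2O, −78 °C; 16; MgBr2/MeOH) should give the ring B tertiary boronate F2. Zweifel olefination (vinyllithium; I2; NaOMe) gives the ring B vinyl silyl ether F3. Bu4NF in THF frees the ring A carbinol F4, and carbamoylation (iPr2NCOCl, Et3N) gives the ring A carbamate F5. A second lithiation–borylation with 16 gives the ring A tertiary boronate F6, and a second Zweifel olefination gives 22.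

Step 9. The C–O coupling may be sluggish because the phenoxide of 4 is deactivated by its para acetyl group and both partners carry ortho substituents, so reductive loss of iodine from 10 can take over. The fallback reverses the polarity to a nucleophilic aromatic substitution, setting out from 10 and coming back at 11. Copper-catalysed hydroxylation of 10 (CuI, 1,10-phenanthroline, KOH, DMSO/H2O, 100 °C) gives the ring B phenol (S)-1-[3-hydroxy-4,5-bis(methoxymethoxy)phenyl]ethyl N,N-diisopropylcarbamate F7. Purchased 1-(4-fluoro-3-hydroxyphenyl)ethanone F8 is protected (MOMCl, iPr2NEt) as 1-[4-fluoro-3-(methoxymethoxy)phenyl]ethanone F9. The phenoxide of F7 then displaces the fluoride of F9, which is activated by the para acetyl group (K2CO3, DMSO, 110 °C), to give 11.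

Step 14. Ate-complex formation at the two hindered tertiary boronic esters may be incomplete, so that only one site is vinylated, and iodine may attack the trisubstituted alkenes. The fallback replaces the Zweifel reaction by one-carbon homologation and methylenation, setting out from 19 and coming back at 22. Matteson homologation with chloromethyllithium (BrCH2Cl, n-BuLi, THF, −78 °C → rt) gives the bis(primary boronic ester) F10 with retention at both quaternary carbons. Oxidation (NaOH, H2O2) gives the diol F11, Dess–Martin periodinane gives the dialdehyde F12, and Wittig methylenation (Ph3PCH3Br, KOtBu, THF) gives 22.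

**Further compounds**

F1 | step 13 | ring A (R)-tert-butyldimethylsilyl ether, ring B (S)-carbamate | C[C@@H](O[Si](C)(C)C(C)(C)C)c1ccc(Oc2cc([C@H](C)OC(=O)N(C(C)C)C(C)C)cc(OCOC)c2OCOC)c(OCOC)c1
F2 | step 13 | ring A silyl ether, ring B tertiary pinacol boronate | C[C@@H](O[Si](C)(C)C(C)(C)C)c1ccc(Oc2cc([C@](C)(B3OC(C)(C)C(C)(C)O3)CC/C=C(\C)CCC=C(C)C)cc(OCOC)c2OCOC)c(OCOC)c1
F3 | step 13 | ring A silyl ether, ring B vinyl quaternary centre | C[C@@H](O[Si](C)(C)C(C)(C)C)c1ccc(Oc2cc([C@](C)(C=C)CC/C=C(\C)CCC=C(C)C)cc(OCOC)c2OCOC)c(OCOC)c1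
F4 | step 13 | ring A (R)-carbinol, ring B vinyl quaternary centre | C[C@@H](O)c1ccc(Oc2cc([C@](C)(C=C)CC/C=C(\C)CCC=C(C)C)cc(OCOC)c2OCOC)c(OCOC)c1
F5 | step 13 | ring A (R)-carbamate, ring B vinyl quaternary centre | C[C@@H](OC(=O)N(C(C)C)C(C)C)c1ccc(Oc2cc([C@](C)(C=C)CC/C=C(\C)CCC=C(C)C)cc(OCOC)c2OCOC)c(OCOC)c1
F6 | step 13 | ring A tertiary pinacol boronate, ring B vinyl quaternary centre | CC1(C)OB(OC1(C)C)[C@@](C)(CC/C=C(\C)CCC=C(C)C)c1ccc(Oc2cc([C@](C)(C=C)CC/C=C(\C)CCC=C(C)C)cc(OCOC)c2OCOC)c(OCOC)c1
F7 | step 9 | (S)-1-[3-hydroxy-4,5-bis(methoxymethoxy)phenyl]ethyl N,N-diisopropylcarbamate | C[C@H](OC(=O)N(C(C)C)C(C)C)c1cc(O)c(OCOC)c(OCOC)c1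
F8 | step 9 | 1-(4-fluoro-3-hydroxyphenyl)ethanone (purchased) | CC(=O)c1ccc(F)c(O)c1
F9 | step 9 | 1-[4-fluoro-3-(methoxymethoxy)phenyl]ethanone | CC(=O)c1ccc(F)c(OCOC)c1
F10 | step 14 | bis(homologated primary pinacol boronate), CH2Bpin on each quaternary carbon | CC1(C)OB(OC1(C)C)C[C@@](C)(CC/C=C(\C)CCC=C(C)C)c1ccc(Oc2cc([C@](C)(CB3OC(C)(C)C(C)(C)O3)CC/C=C(\C)CCC=C(C)C)cc(OCOC)c2OCOC)c(OCOC)c1
F11 | step 14 | bis(primary alcohol), CH2OH on each quaternary carbon | OC[C@@](C)(CC/C=C(\C)CCC=C(C)C)c1ccc(Oc2cc([C@](C)(CO)CC/C=C(\C)CCC=C(C)C)cc(OCOC)c2OCOC)c(OCOC)c1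
F12 | step 14 | dialdehyde, CHO on each quaternary carbon | O=C[C@@](C)(CC/C=C(\C)CCC=C(C)C)c1ccc(Oc2cc([C@](C)(C=O)CC/C=C(\C)CCC=C(C)C)cc(OCOC)c2OCOC)c(OCOC)c1
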